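Locants used throughout: the cyclohexane (ring A) is numbered C1 (ethyl), C2 (methyl), C3 (aryl), C4 (methyl), C5 (aryl), C6 (spiro carbon); the same atoms keep these locants in every intermediate. Compound numbers are those of the list after the steps.

## Analysis of the target

Tatanan B is a spiro[5.5]undecane in which a cyclohexane (ring A) shares its quaternary carbon C6 with a 2,5-dimethoxycyclohexa-2,5-dien-1-one (ring B), C6 being the 4-position of the dienone. Every carbon of ring A is substituted (ethyl on C1, methyl on C2 and C4, 2,4,5-trimethoxyphenyl on C3 and C5), so C1–C6 are six contiguous stereocentres. The ethyl group, the C2 methyl and both aryl groups lie on one face and the C4 methyl on the other; in the chair everything is equatorial except the C2 methyl, and at C6 the CH= arm of ring B is axial (on the face of the C2 methyl) and the C(OMe)= arm equatorial. The cross-conjugated dienone is sensitive to acid (dienone–phenol rearrangement), to reduction and to nucleophiles, and the three electron-rich arenes are sensitive to oxidants and strong electrophiles. The difficulty lies in a ring A without any heteroatom handle, a quaternary spiro centre between two substituted carbons, two identical aryl groups on non-equivalent carbons, and a C2 methyl that must end axial. Ring B has the oxygen pattern of the C5 aryl: it is a 4-hydroxy-2,5-dimethoxyphenyl ring dearomatised at its ipso carbon, so C5 can carry two identical phenols, one of which becomes ring B. The strategy rests on the aryl group at C3: its methoxy oxygen ortho to C3 can serve as the carbonyl oxygen of an ortho-quinone methide with exocyclic carbon C3 and be bonded for a time to C1, so that the C2–C3 bond is made inside a six-membered ring.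

## Retrosynthetic reasoning

**30 back to 28.** The last two operations change no skeletal bond: O-methylation of the one remaining phenol (29 to 30) and hydrogenation of a vinyl group to the C1 ethyl (28 to 29). One phenol stays free this long because the ring closure before it needs free phenols.

**28 to 27, cut at C1–C6.** C6 is quaternary and is the former ipso carbon of an aryl ring already attached to C5. Making this bond last closes ring A and creates ring B in one event. The forward reaction, a palladium π-allyl attack by a phenol para carbon, must choose the internal allyl terminus, must use one of the two twin phenols, and must set C1, C5 and C6.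

**27 to 22 and 23, cut at C1–vinyl.** Carbonate 27 comes from 26 (desilylation), 25 (carbonate formation) and 24 (phenol methylation). Allylic alcohol 24 comes from lactol 22 and vinylmagnesium bromide 23. A branched allylic carbonate gives the same π-allyl complex as a linear one, so an olefination–reduction sequence is not needed, and the C2 stereocentre is never exposed, α to an aldehyde, to basic olefination conditions.

**22 to 21 to 20 and 18, the key cut at C2–C3 and O–C1.** Tying the ortho oxygen of the C3 aryl to C1 turns the acyclic C2/C3 problem into the endo/exo and alkene-geometry question of a hetero-Diels–Alder reaction between quinone methide 20 and an (E)-propenyl ether. The acetal carbon is C1 at the aldehyde oxidation level. The forward reaction needs the right regiochemistry, endo addition, retention of the E geometry and the right face of 20. The facial question does not solve itself: in the allylic-strain conformer of 20 (C4–H eclipsing the exocyclic double bond) the C4 methyl and the bis-aryl carbon C5 sit on opposite faces, a dienophile would enter past the methyl group, anti to C5, and the target needs the new C2–C3 bond on the face of C5. Control is therefore moved to the enol ether. Its O-alkyl group is lost in the step from 21 to 22 and is a free choice, so the ethyl group is replaced by (1S,2R)-2-phenylcyclohexyl (18), whose phenyl ring blocks one face of the enol ether; through the endo rule this fixes the face of 20.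

**20 to 14 to 13 to 10 and 11, cut at aryl–C3.** Reagent control needs a low temperature, so 20 is released from aryl carbonate 14 by carbonate transposition and elimination on magnesium and not by thermal dehydration. Carbonate 14 is made from diol 13. Diol 13 results from ortho-hydroxyalkylation of 3,4-dimethoxyphenol 11 (as its magnesium salt 12) with aldehyde 10. The carbinol centre formed here is lost again in 20.

**10 to 7 and 8, cut at C4–C5.** C5 is a doubly benzylic cation synthon (9) and C4 is the α-carbon of propanal 8. An amine catalyst sets C4, the only stereocentre, because the two aryl groups on C5 are identical. Cation 9 is the O-silylated equivalent of a bis-aryl para-quinone methide; using it directly keeps both silyl ethers in place and avoids a re-silylation.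

**7 to 3 and 4; 3 to 2 to 1.** The symmetrical carbinol 7 comes from two aryllithiums 5 and ethyl formate 4. The bromide 3 comes from silyl ether 2 of 2,5-dimethoxyphenol 1 by bromination para to the silyloxy group.

**18 to 17 to 15 and 16.** The enol ether is made from the commercial alcohol 15 by allylation with 16 and E-selective isomerisation of the allyl ether 17.

## Alternatives that were turned down

**Alternative 1: twofold C–H arylation of a symmetric cyclohexane.**
- Disconnection: both aryl–ring bonds (C3–aryl, C5–aryl) are cut from ketal amide A3. In the forward step Pd(OAc)2/AgOAc and the 8-aminoquinoline amide on C4 direct two β-C–H arylations with iodide A2, cis to the amide, to give the meso compound A1.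
- For: ring A exists from the start, and both aryl groups are placed in one operation with a cis relation that the palladacycle enforces. Epimerisation at C4 (α to the carbonyl) would then give the aryl/C4/aryl trans,trans array of the target.
- Against: A1 is achiral, so C2 and C6 must be told apart by an enantioselective desymmetrisation. The amide carbon must be cut down to a methyl group. The C2 methyl must be installed cis to the C3 aryl, against the usual sense of enolate alkylation. The whole of ring B must be built on a ketone carbon next to an aryl-bearing centre. A second arylation of a methylene C–H with an ortho-substituted, electron-rich iodide is also expected to be slow.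
- Comparison: for the C3/C4/C5 relation this route is stronger, since that relation is cyclic and fixed, whereas the chosen route depends on a contested facial selection. The chosen route instead has every carbon of ring B in place as a phenol, reaches C6 by one bond formation, and takes its absolute configuration from one catalytic step.

**Alternative 2: three-component amine cascade around a nitro group.**
- Disconnection: ring A is cut at C3–C4, C1–C2 and C5=C6. In the forward step a diarylprolinol silyl ether takes 8, nitroalkene A5 and enal A6 through Michael addition, nitronate Michael addition and aldol condensation to cyclohexenecarbaldehyde A4.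
- For: ring A and four stereocentres arise in one flask from trivial components with catalyst-controlled absolute configuration and no mismatched element. In step count to a six-membered ring and in enantiocontrol it is stronger than the chosen route.
- Against: C2 carries a nitro group where the target has a methyl group, and the cascade is expected to place it trans to both neighbours, while the target needs the C2 substituent cis to the C3 aryl and the C1 ethyl. C5 has no aryl group. C6 carries a formyl group from which a quaternary spiro centre and a dimethoxydienone ring would have to be built.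
- Comparison: the chosen route is longer to ring A, but every ring A carbon arrives with its final substituent and ring B comes from an aryl group.

**Alternative 3: palladium ipso-allylation as the organising step.**
- Disconnection: C1–C6 is cut. In the forward step a π-allylpalladium complex is attacked at its internal carbon by the para carbon of one twin phenol, giving A7.
- For: it forms ring A, ring B and the quaternary centre together and uses the twin phenols. It is so well suited that the chosen route ends with it: A7 is identical with 28 and arises in step 15 from carbonate 27.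
- Against, as a strategy on its own: it moves the whole stereochemical burden of C2, C3 and C4 onto an open-chain precursor and says nothing on how the C2–C3 bond is made.
- Comparison: for the last carbon–carbon bond the two strategies coincide. The chosen one adds the temporary chroman, which makes C2–C3, ties the C2/C3 relation to a cycloaddition and delivers C1 as an acetal ready to become the allyl unit.

Key step: step 9

Assumption 1: the enol ether of (1S,2R)-2-phenylcyclohexanol is taken to react in its s-trans conformation on the face away from the phenyl ring, which gives the C1/C2 configuration drawn for 21; if the sense were opposite, the (1R,2S) alcohol would be used with no other change.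
Assumption 2: the target structure fixes six stereocentres and no axis, so slowly interconverting rotamers about the C5–aryl bond, if they exist, are treated as one compound.

## Steps

Step 1
Reactants: 1 2,5-dimethoxyphenol
Product: 2 (2,5-dimethoxyphenoxy)triisopropylsilane
Conditions: TIPSCl, imidazole, DMF, rt
Reagents that add atoms: triisopropylsilyl chloride, CC(C)[Si](Cl)(C(C)C)C(C)C
Why: Silylation of a phenol; the bulky aryl silyl ether should survive organolithium, Grignard, amine and dilute acid conditions and is removed by fluoride when the twin phenols are needed.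

Step 2
Reactants: 2 (2,5-dimethoxyphenoxy)triisopropylsilane
Product: 3 (4-bromo-2,5-dimethoxyphenoxy)triisopropylsilane
Conditions: N-bromosuccinimide, MeCN, 0 °C to rt
Reagents that add atoms: N-bromosuccinimide, O=C1CCC(=O)N1Br
Why: Electrophilic aromatic bromination; C4 is para to the silyloxy group and ortho to a methoxy group, whereas C6 is flanked by two oxygen substituents and C3 is activated by one methoxy group only, so the 4-bromide should dominate.

Step 3
Reactants: 3 (4-bromo-2,5-dimethoxyphenoxy)triisopropylsilane (2 equiv); 4 ethyl formate (0.5 equiv per 3)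
Product: 7 bis[2,5-dimethoxy-4-(triisopropylsilyloxy)phenyl]methanol, via aryllithium 5 (not isolated), via aryl aldehyde 6 (not isolated)
Conditions: n-BuLi, THF, −78 °C; then HCO2Et, −78 to 0 °C; NH4Cl (aq)
Reagents that add atoms: none
Why: Bromine–lithium exchange followed by double addition to a formate ester, the standard route to symmetrical diaryl carbinols; lithium para to the silyloxy group cannot undergo a retro-Brook shift.

Step 4
Reactants: 7 bis[2,5-dimethoxy-4-(triisopropylsilyloxy)phenyl]methanol; 8 propanal (3 equiv)
Product: 10 (2S)-3,3-bis[2,5-dimethoxy-4-(triisopropylsilyloxy)phenyl]-2-methylpropanal, via diarylmethylium ion 9 (not isolated)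
Conditions: (R)-2-[diphenyl(trimethylsilyloxy)methyl]pyrrolidine (20 mol %), CF3CO2H (20 mol %), CH2Cl2, 0 °C
Reagents that add atoms: none
Why: Enamine catalysis combined with SN1 ionisation: acid removes the hydroxyl group of 7 as water to give the doubly donor-stabilised cation 9, the O-silylated equivalent of a para-quinone methide, which alkylates the E-enamine of propanal. The diphenyl(silyloxy)methyl group of the (R)-catalyst shields one enamine face, so 9 adds to the open face and C4 is formed S; C5 carries two identical aryl groups and is not a stereocentre.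

Step 5
Reactants: 11 3,4-dimethoxyphenol; 10 (2S)-3,3-bis[2,5-dimethoxy-4-(triisopropylsilyloxy)phenyl]-2-methylpropanal
Product: 13 2-{(2S)-3,3-bis[2,5-dimethoxy-4-(triisopropylsilyloxy)phenyl]-1-hydroxy-2-methylpropyl}-4,5-dimethoxyphenol (both epimers at the carbinol carbon C3), via bromomagnesium phenoxide 12 (not isolated)
Conditions: EtMgBr (1.0 equiv), Et2O, 0 °C; solvent changed to CH2Cl2; then 10, rt; NH4Cl (aq)
Reagents that add atoms: none
Why: ortho-Specific hydroxyalkylation of a magnesium phenoxide: the aldehyde is bound to magnesium and delivered through a six-membered transition state to the free ortho carbon para to the 3-methoxy group, not to the crowded carbon between two oxygen substituents. The carbinol centre at C3 forms as a mixture, which does not matter because C3 becomes sp2 in step 9; the weakly basic phenoxide in a non-polar medium should leave C4 untouched.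

Step 6
Reactants: 13 2-{(2S)-3,3-bis[2,5-dimethoxy-4-(triisopropylsilyloxy)phenyl]-1-hydroxy-2-methylpropyl}-4,5-dimethoxyphenol
Product: 14 2-{(2S)-3,3-bis[2,5-dimethoxy-4-(triisopropylsilyloxy)phenyl]-1-hydroxy-2-methylpropyl}-4,5-dimethoxyphenyl tert-butyl carbonate
Conditions: Boc2O (1.05 equiv), i-Pr2NEt, DMAP (5 mol %), CH2Cl2, −20 °C
Reagents that add atoms: di-tert-butyl dicarbonate, CC(C)(C)OC(=O)OC(=O)OC(C)(C)C
Why: Chemoselective O-acylation of the more acidic and more nucleophilic phenol in the presence of a hindered secondary benzylic alcohol; the aryl carbonate is the trigger that releases the quinone methide at low temperature.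

Step 7
Reactants: 15 (1S,2R)-2-phenylcyclohexan-1-ol; 16 allyl bromide
Product: 17 (1S,2R)-2-phenylcyclohexyl prop-2-enyl ether
Conditions: NaH, THF/DMF, 0 °C to rt
Reagents that add atoms: none
Why: Williamson ether synthesis on the sodium alkoxide; neither stereocentre of the auxiliary is involved.

Step 8
Reactants: 17 (1S,2R)-2-phenylcyclohexyl prop-2-enyl ether
Product: 18 (1S,2R)-2-phenylcyclohexyl (E)-prop-1-enyl ether
Conditions: [Ir(cod)(PMePh2)2]PF6 (2 mol %, activated with H2), THF, rt
Reagents that add atoms: none
Why: Iridium hydride-catalysed 1,3-hydrogen shift of an allyl ether, which gives the (E)-propenyl ether under kinetic control.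

Step 9
Reactants: 14 2-{(2S)-3,3-bis[2,5-dimethoxy-4-(triisopropylsilyloxy)phenyl]-1-hydroxy-2-methylpropyl}-4,5-dimethoxyphenyl tert-butyl carbonate; 18 (1S,2R)-2-phenylcyclohexyl (E)-prop-1-enyl ether (3 equiv)
Product: 21 (2R,3R,4R)-4-{(2R)-1,1-bis[2,5-dimethoxy-4-(triisopropylsilyloxy)phenyl]propan-2-yl}-6,7-dimethoxy-3-methyl-2-{[(1S,2R)-2-phenylcyclohexyl]oxy}-3,4-dihydro-2H-chromene, via transposed benzylic carbonate 19 (not isolated), via ortho-quinone methide 20 (not isolated)
Conditions: t-BuMgCl (1.1 equiv), toluene, −78 °C to rt; NH4Cl (aq)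
Reagents that add atoms: none
Why: t-BuMgCl deprotonates the benzylic alcohol, the alkoxide takes over the carbonate from the neighbouring phenol (19), and on warming the magnesium phenoxide expels tert-butyl carbonate to give the E-configured ortho-quinone methide 20, an electron-poor 1-oxadiene. 20 and the electron-rich enol ether 18 then combine in an inverse-electron-demand hetero-Diels–Alder reaction, concerted but asynchronous, with the C2–C3 bond ahead of the O–C1 bond and the oxygen-bearing carbon of 18 going to the carbonyl oxygen for electronic reasons. The dihydropyran ring of the chroman is closed by this [4+2] cycloaddition, which also restores the arene. The closest known reaction type is the low-temperature cycloaddition of magnesium-generated ortho-quinone methides with enol ethers of trans-2-phenylcyclohexanol. C1: the alkoxy group takes the endo position, cis to the C3 side chain, and its face is set by the auxiliary; C2: the E geometry of 18 is retained, so the methyl group is trans to the alkoxy group and trans to the C3 side chain, which is the cis C2-methyl/C3-aryl relation of ring A; C3: through the endo rule the face of 20 follows from the face of 18 and is therefore under auxiliary control. The selectivity that matters is this facial one: in the allylic-strain conformer of 20 (C4–H eclipsing the exocyclic double bond) the methyl group and the bis-aryl carbon C5 lie on opposite faces, the substrate alone would react on the methyl face, and the target needs the new C2–C3 bond on the face of C5. The phenyl ring of the auxiliary blocks one face of the s-trans enol ether and has to override this bias at low temperature; this mismatched pairing is the main risk of the route.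

Step 10
Reactants: 21 (2R,3R,4R)-4-{(2R)-1,1-bis[2,5-dimethoxy-4-(triisopropylsilyloxy)phenyl]propan-2-yl}-6,7-dimethoxy-3-methyl-2-{[(1S,2R)-2-phenylcyclohexyl]oxy}-3,4-dihydro-2H-chromene
Product: 22 (3R,4R)-4-{(2R)-1,1-bis[2,5-dimethoxy-4-(triisopropylsilyloxy)phenyl]propan-2-yl}-6,7-dimethoxy-3-methyl-3,4-dihydro-2H-chromen-2-ol (both anomers)
Conditions: 1 M HCl, THF, rt
Reagents that add atoms: water, O
Why: Acid-catalysed hydrolysis of the mixed acetal through its oxocarbenium ion; C2, C3 and C4 are not involved, aryl triisopropylsilyl ethers tolerate dilute acid, and alcohol 15 is recovered.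

Step 11
Reactants: 22 (3R,4R)-4-{(2R)-1,1-bis[2,5-dimethoxy-4-(triisopropylsilyloxy)phenyl]propan-2-yl}-6,7-dimethoxy-3-methyl-3,4-dihydro-2H-chromen-2-ol; 23 vinylmagnesium bromide (4 equiv)
Product: 24 (4R,5R,6R)-7,7-bis[2,5-dimethoxy-4-(triisopropylsilyloxy)phenyl]-5-(2-hydroxy-4,5-dimethoxyphenyl)-4,6-dimethylhept-1-en-3-ol (both epimers at the carbinol carbon C1)
Conditions: THF, 0 °C to rt; NH4Cl (aq), neutral work-up
Reagents that add atoms: none
Why: Grignard addition to the open hydroxy aldehyde form of the lactol (the first equivalent deprotonates and opens it); addition at 0 °C should be faster than enolisation at C2. Both C1 epimers are acceptable because C1 becomes an allyl terminus in step 15.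

Step 12
Reactants: 24 (4R,5R,6R)-7,7-bis[2,5-dimethoxy-4-(triisopropylsilyloxy)phenyl]-5-(2-hydroxy-4,5-dimethoxyphenyl)-4,6-dimethylhept-1-en-3-ol
Product: 25 (4R,5R,6R)-7,7-bis[2,5-dimethoxy-4-(triisopropylsilyloxy)phenyl]-4,6-dimethyl-5-(2,4,5-trimethoxyphenyl)hept-1-en-3-ol
Conditions: MeI, K2CO3, acetone, rt
Reagents that add atoms: iodomethane, CI
Why: Williamson methylation of the phenoxide; K2CO3 does not deprotonate the secondary alcohol and, without a protic solvent, should leave the aryl silyl ethers intact. Capping this phenol now prevents its O-allylation in step 15.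

Step 13
Reactants: 25 (4R,5R,6R)-7,7-bis[2,5-dimethoxy-4-(triisopropylsilyloxy)phenyl]-4,6-dimethyl-5-(2,4,5-trimethoxyphenyl)hept-1-en-3-ol
Product: 26 (4R,5R,6R)-7,7-bis[2,5-dimethoxy-4-(triisopropylsilyloxy)phenyl]-4,6-dimethyl-5-(2,4,5-trimethoxyphenyl)hept-1-en-3-yl methyl carbonate
Conditions: ClCO2Me, pyridine, DMAP (cat.), CH2Cl2, 0 °C
Reagents that add atoms: methyl chloroformate, COC(Cl)=O
Why: Acylation of the allylic alcohol to its methyl carbonate, the leaving group for π-allyl formation, which also supplies methoxide as internal base.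

Step 14
Reactants: 26 (4R,5R,6R)-7,7-bis[2,5-dimethoxy-4-(triisopropylsilyloxy)phenyl]-4,6-dimethyl-5-(2,4,5-trimethoxyphenyl)hept-1-en-3-yl methyl carbonate
Product: 27 (4R,5R,6R)-7,7-bis(4-hydroxy-2,5-dimethoxyphenyl)-4,6-dimethyl-5-(2,4,5-trimethoxyphenyl)hept-1-en-3-yl methyl carbonate
Conditions: Bu4NF (2.5 equiv), AcOH (3 equiv), THF, 0 °C
Reagents that add atoms: none
Why: Fluoride cleavage of both aryl silyl ethers; acetic acid keeps the phenols protonated so that they do not attack the carbonate.

Step 15
Reactants: 27 (4R,5R,6R)-7,7-bis(4-hydroxy-2,5-dimethoxyphenyl)-4,6-dimethyl-5-(2,4,5-trimethoxyphenyl)hept-1-en-3-yl methyl carbonate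
Product: 28 (6S,7R,8R,9S,10R,11R)-7-ethenyl-11-(4-hydroxy-2,5-dimethoxyphenyl)-1,4-dimethoxy-8,10-dimethyl-9-(2,4,5-trimethoxyphenyl)spiro[5.5]undeca-1,4-dien-3-one (ring A: vinyl on C1, C2 methyl, C3 aryl and C5 aryl cis to one another, C4 methyl trans; at C6 the C(OMe)= carbon on the face of the C4 methyl)
Conditions: Pd2(dba)3·CHCl3 (5 mol %), PPh3 (20 mol %), CH2Cl2, rt
Reagents that add atoms: none
Why: Intramolecular ipso-Friedel–Crafts allylic alkylation of a para-substituted phenol (Tsuji–Trost type): zerovalent palladium ionises the carbonate of either C1 epimer, the liberated methoxide deprotonates a phenol, and its para carbon, the ipso carbon attached to C5, attacks the internal allyl terminus C1 in a 6-exo closure that is preferred over the eight-membered alternative. The two faces of the allyl unit exchange through the unsubstituted terminus, so C1, C5 and C6 are set in a chair-like transition state with the C3 aryl, the C4 methyl, the spectator C5 aryl and the vinyl group equatorial and the C2 methyl axial. Of the two rotamers of the attacking ring, the one that keeps its methoxy-bearing ortho carbon away from the axial C2 methyl gives the C6 configuration of the target.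

Step 16
Reactants: 28 (6S,7R,8R,9S,10R,11R)-7-ethenyl-11-(4-hydroxy-2,5-dimethoxyphenyl)-1,4-dimethoxy-8,10-dimethyl-9-(2,4,5-trimethoxyphenyl)spiro[5.5]undeca-1,4-dien-3-one
Product: 29 (6S,7R,8S,9S,10R,11R)-7-ethyl-11-(4-hydroxy-2,5-dimethoxyphenyl)-1,4-dimethoxy-8,10-dimethyl-9-(2,4,5-trimethoxyphenyl)spiro[5.5]undeca-1,4-dien-3-one (spatial arrangement as in 28; the descriptor at C8 changes only because ethyl ranks differently from vinyl)
Conditions: H2 (1 atm), RhCl(PPh3)3 (10 mol %), toluene/EtOH 1:1, rt
Reagents that add atoms: none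
Why: Homogeneous hydrogenation with RhCl(PPh3)3 reduces the monosubstituted vinyl group and should leave the trisubstituted, electron-poor dienone double bonds next to the quaternary centre untouched.

Step 17
Reactants: 29 (6S,7R,8S,9S,10R,11R)-7-ethyl-11-(4-hydroxy-2,5-dimethoxyphenyl)-1,4-dimethoxy-8,10-dimethyl-9-(2,4,5-trimethoxyphenyl)spiro[5.5]undeca-1,4-dien-3-one
Product: 30 tatanan B, (6S,7R,8S,9S,10R,11R)-7-ethyl-1,4-dimethoxy-8,10-dimethyl-9,11-bis(2,4,5-trimethoxyphenyl)spiro[5.5]undeca-1,4-dien-3-one (ring A: ethyl, C2 methyl and both aryl groups cis, C4 methyl trans; at C6 the C(OMe)= carbon on the face of the C4 methyl)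
Conditions: MeI, K2CO3, acetone, rt
Reagents that add atoms: iodomethane, CI
Why: Williamson methylation of the last phenol; the dienone has no site that K2CO3 and MeI would attack under these conditions.

## Compound list

1 | 2,5-dimethoxyphenol | COc1ccc(OC)c(O)c1 | starting material
2 | (2,5-dimethoxyphenoxy)triisopropylsilane | COc1ccc(OC)c(O[Si](C(C)C)(C(C)C)C(C)C)c1 | intermediate
3 | (4-bromo-2,5-dimethoxyphenoxy)triisopropylsilane | COc1cc(O[Si](C(C)C)(C(C)C)C(C)C)c(OC)cc1Br | intermediate
4 | ethyl formate | CCOC=O | starting material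
5 | [2,5-dimethoxy-4-(triisopropylsilyloxy)phenyl]lithium | [Li]c1cc(OC)c(O[Si](C(C)C)(C(C)C)C(C)C)cc1OC | intermediate (not isolated)
6 | 2,5-dimethoxy-4-(triisopropylsilyloxy)benzaldehyde | O=Cc1cc(OC)c(O[Si](C(C)C)(C(C)C)C(C)C)cc1OC | intermediate (not isolated)
7 | bis[2,5-dimethoxy-4-(triisopropylsilyloxy)phenyl]methanol | OC(c1cc(OC)c(O[Si](C(C)C)(C(C)C)C(C)C)cc1OC)c1cc(OC)c(O[Si](C(C)C)(C(C)C)C(C)C)cc1OC | intermediate
8 | propanal | CCC=O | starting material
9 | bis[2,5-dimethoxy-4-(triisopropylsilyloxy)phenyl]methylium ion | [CH+](c1cc(OC)c(O[Si](C(C)C)(C(C)C)C(C)C)cc1OC)c1cc(OC)c(O[Si](C(C)C)(C(C)C)C(C)C)cc1OC | intermediate (not isolated)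
10 | (2S)-3,3-bis[2,5-dimethoxy-4-(triisopropylsilyloxy)phenyl]-2-methylpropanal | O=C[C@@H](C)C(c1cc(OC)c(O[Si](C(C)C)(C(C)C)C(C)C)cc1OC)c1cc(OC)c(O[Si](C(C)C)(C(C)C)C(C)C)cc1OC | intermediate
11 | 3,4-dimethoxyphenol | COc1ccc(O)cc1OC | starting material
12 | bromomagnesium 3,4-dimethoxyphenoxide | COc1ccc(O[Mg]Br)cc1OC | intermediate (not isolated)
13 | 2-{(2S)-3,3-bis[2,5-dimethoxy-4-(triisopropylsilyloxy)phenyl]-1-hydroxy-2-methylpropyl}-4,5-dimethoxyphenol, both C3 epimers | OC([C@@H](C)C(c1cc(OC)c(O[Si](C(C)C)(C(C)C)C(C)C)cc1OC)c1cc(OC)c(O[Si](C(C)C)(C(C)C)C(C)C)cc1OC)c1cc(OC)c(OC)cc1O | intermediate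
14 | 2-{(2S)-3,3-bis[2,5-dimethoxy-4-(triisopropylsilyloxy)phenyl]-1-hydroxy-2-methylpropyl}-4,5-dimethoxyphenyl tert-butyl carbonate | CC(C)(C)OC(=O)Oc1cc(OC)c(OC)cc1C(O)[C@@H](C)C(c1cc(OC)c(O[Si](C(C)C)(C(C)C)C(C)C)cc1OC)c1cc(OC)c(O[Si](C(C)C)(C(C)C)C(C)C)cc1OC | intermediate
15 | (1S,2R)-2-phenylcyclohexan-1-ol (trans) | O[C@H]1CCCC[C@@H]1c1ccccc1 | starting material
16 | allyl bromide (3-bromoprop-1-ene) | C=CCBr | starting material
17 | (1S,2R)-2-phenylcyclohexyl prop-2-enyl ether | C=CCO[C@H]1CCCC[C@@H]1c1ccccc1 | intermediate
18 | (1S,2R)-2-phenylcyclohexyl (E)-prop-1-enyl ether | C/C=C/O[C@H]1CCCC[C@@H]1c1ccccc1 | intermediate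
19 | chloromagnesium 2-{(2S)-3,3-bis[2,5-dimethoxy-4-(triisopropylsilyloxy)phenyl]-1-(tert-butoxycarbonyloxy)-2-methylpropyl}-4,5-dimethoxyphenoxide | CC(C)(C)OC(=O)OC([C@@H](C)C(c1cc(OC)c(O[Si](C(C)C)(C(C)C)C(C)C)cc1OC)c1cc(OC)c(O[Si](C(C)C)(C(C)C)C(C)C)cc1OC)c1cc(OC)c(OC)cc1O[Mg]Cl | intermediate (not isolated)
20 | (6E)-6-{3,3-bis[2,5-dimethoxy-4-(triisopropylsilyloxy)phenyl]-2-methylpropylidene}-3,4-dimethoxycyclohexa-2,4-dien-1-one, C4 configured as in 10 | O=C1C=C(OC)C(OC)=C\C1=C/[C@@H](C)C(c1cc(OC)c(O[Si](C(C)C)(C(C)C)C(C)C)cc1OC)c1cc(OC)c(O[Si](C(C)C)(C(C)C)C(C)C)cc1OC | intermediate (not isolated)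
21 | (2R,3R,4R)-4-{(2R)-1,1-bis[2,5-dimethoxy-4-(triisopropylsilyloxy)phenyl]propan-2-yl}-6,7-dimethoxy-3-methyl-2-{[(1S,2R)-2-phenylcyclohexyl]oxy}-3,4-dihydro-2H-chromene (2,3-trans, 3,4-trans, 2,4-cis) | c1ccccc1[C@H]1CCCC[C@@H]1O[C@H]1[C@H](C)[C@H](c2cc(OC)c(OC)cc2O1)[C@@H](C)C(c1cc(OC)c(O[Si](C(C)C)(C(C)C)C(C)C)cc1OC)c1cc(OC)c(O[Si](C(C)C)(C(C)C)C(C)C)cc1OC | intermediate
22 | (3R,4R)-4-{(2R)-1,1-bis[2,5-dimethoxy-4-(triisopropylsilyloxy)phenyl]propan-2-yl}-6,7-dimethoxy-3-methyl-3,4-dihydro-2H-chromen-2-ol, both anomers | OC1[C@H](C)[C@H](c2cc(OC)c(OC)cc2O1)[C@@H](C)C(c1cc(OC)c(O[Si](C(C)C)(C(C)C)C(C)C)cc1OC)c1cc(OC)c(O[Si](C(C)C)(C(C)C)C(C)C)cc1OC | intermediate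
23 | vinylmagnesium bromide | C=C[Mg]Br | starting material
24 | (4R,5R,6R)-7,7-bis[2,5-dimethoxy-4-(triisopropylsilyloxy)phenyl]-5-(2-hydroxy-4,5-dimethoxyphenyl)-4,6-dimethylhept-1-en-3-ol, both C1 epimers | C=CC(O)[C@H](C)[C@H](c1cc(OC)c(OC)cc1O)[C@@H](C)C(c1cc(OC)c(O[Si](C(C)C)(C(C)C)C(C)C)cc1OC)c1cc(OC)c(O[Si](C(C)C)(C(C)C)C(C)C)cc1OC | intermediate
25 | (4R,5R,6R)-7,7-bis[2,5-dimethoxy-4-(triisopropylsilyloxy)phenyl]-4,6-dimethyl-5-(2,4,5-trimethoxyphenyl)hept-1-en-3-ol | C=CC(O)[C@H](C)[C@H](c1cc(OC)c(OC)cc1OC)[C@@H](C)C(c1cc(OC)c(O[Si](C(C)C)(C(C)C)C(C)C)cc1OC)c1cc(OC)c(O[Si](C(C)C)(C(C)C)C(C)C)cc1OC | intermediate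
26 | (4R,5R,6R)-7,7-bis[2,5-dimethoxy-4-(triisopropylsilyloxy)phenyl]-4,6-dimethyl-5-(2,4,5-trimethoxyphenyl)hept-1-en-3-yl methyl carbonate | C=CC(OC(=O)OC)[C@H](C)[C@H](c1cc(OC)c(OC)cc1OC)[C@@H](C)C(c1cc(OC)c(O[Si](C(C)C)(C(C)C)C(C)C)cc1OC)c1cc(OC)c(O[Si](C(C)C)(C(C)C)C(C)C)cc1OC | intermediate
27 | (4R,5R,6R)-7,7-bis(4-hydroxy-2,5-dimethoxyphenyl)-4,6-dimethyl-5-(2,4,5-trimethoxyphenyl)hept-1-en-3-yl methyl carbonate | C=CC(OC(=O)OC)[C@H](C)[C@H](c1cc(OC)c(OC)cc1OC)[C@@H](C)C(c1cc(OC)c(O)cc1OC)c1cc(OC)c(O)cc1OC | intermediate
28 | (6S,7R,8R,9S,10R,11R)-7-ethenyl-11-(4-hydroxy-2,5-dimethoxyphenyl)-1,4-dimethoxy-8,10-dimethyl-9-(2,4,5-trimethoxyphenyl)spiro[5.5]undeca-1,4-dien-3-one (vinyl, C2 methyl and both aryl groups cis; C4 methyl trans) | C=C[C@@H]1[C@H](C)[C@H](c2cc(OC)c(OC)cc2OC)[C@@H](C)[C@H](c2cc(OC)c(O)cc2OC)[C@]12C=C(OC)C(=O)C=C2OC | intermediate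
29 | (6S,7R,8S,9S,10R,11R)-7-ethyl-11-(4-hydroxy-2,5-dimethoxyphenyl)-1,4-dimethoxy-8,10-dimethyl-9-(2,4,5-trimethoxyphenyl)spiro[5.5]undeca-1,4-dien-3-one (spatial arrangement as in 28) | CC[C@@H]1[C@H](C)[C@H](c2cc(OC)c(OC)cc2OC)[C@@H](C)[C@H](c2cc(OC)c(O)cc2OC)[C@]12C=C(OC)C(=O)C=C2OC | intermediate
30 | tatanan B, (6S,7R,8S,9S,10R,11R)-7-ethyl-1,4-dimethoxy-8,10-dimethyl-9,11-bis(2,4,5-trimethoxyphenyl)spiro[5.5]undeca-1,4-dien-3-one | CC[C@@H]1[C@H](C)[C@H](c2cc(OC)c(OC)cc2OC)[C@@H](C)[C@H](c2cc(OC)c(OC)cc2OC)[C@]12C=C(OC)C(=O)C=C2OC | target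

## Step count and least certain steps

Total: 17 steps. Longest linear sequence: 15 steps from 1 (steps 1–6 and 9–17); the two steps to enol ether 18 (steps 7 and 8) join at step 9.

**Step 9 (key step).**
- What may go wrong: facial selection against the substrate. The allylic-strain conformer of 20 favours bond formation on the C4-methyl face, and the auxiliary must enforce the face of C5. If the substrate wins, the C2,C3-epimeric chroman results, and a leak through the exo mode would disturb the C2/C3 relation. A 1,5-hydrogen shift from C4 of 20 to a vinylphenol would also erase the C4 centre, and 20 may dimerise if the cycloaddition is slow.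
- Fallback, from 10 and 11, returning at 22: the aryl group is made the nucleophile, so the same conformer works for the route and not against it. Knoevenagel condensation of 10 with Meldrum's acid gives the alkylidene derivative F1. Yb(OTf)3-catalysed Friedel–Crafts conjugate addition of 11, followed by lactonisation with loss of acetone and CO2, gives the dihydrocoumarin F2; here the arene enters anti to C5 with C4–H eclipsing the double bond, which is the C3 configuration the target needs. Enolate methylation (LiN(SiMe3)2, MeI, −78 °C) anti to the C3 side chain gives the trans 3-methyl lactone F3. Reduction with i-Bu2AlH at −78 °C gives lactol 22.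

**Step 4.**
- What may go wrong: incomplete ionisation of 7 under an acid mild enough for the silyl ether of the catalyst, loss of the catalyst's silyl group, Friedel–Crafts self-alkylation of 9 with the electron-rich arenes, or partial racemisation of 10 through its enol.
- Fallback, from 7, returning at 10: an auxiliary-controlled enolate alkylation. Carbinol 7 is acetylated (Ac2O, pyridine) to the diarylmethyl acetate F4. The chlorotitanium enolate of (R)-4-benzyl-3-propanoyl-1,3-oxazolidin-2-one (TiCl4, i-Pr2NEt, CH2Cl2) is alkylated by the cation that TiCl4 releases from F4, on the face away from the benzyl group, to give the imide F5. LiBH4 removes the oxazolidinone to give the primary alcohol F6, and Dess–Martin periodinane oxidises it to 10.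

**Step 5.**
- What may go wrong: epimerisation at C4 through a magnesium enolate of the hindered aldehyde, slow addition, attack at the crowded ortho carbon, or addition of a second phenoxide to a quinone methide formed too early (bisphenol formation).
- Fallback, from 11 and 10, returning at 13: the aryl–C3 bond is made by an aryllithium at low temperature. Bromination of 11 (N-bromosuccinimide) gives 2-bromo-4,5-dimethoxyphenol F7, and allylation (allyl bromide, K2CO3) gives the allyl ether F8. Bromine–lithium exchange (n-BuLi, −78 °C) and addition to 10 give the carbinol F9. Deallylation with Pd(PPh3)4 and morpholine under neutral conditions gives 13.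

**Step 15.**
- What may go wrong: O-allylation in place of ipso C-allylation, attack by the other twin phenol or through a transition state with an axial vinyl group (wrong C1 or C5), the other rotamer of the attacking ring (wrong C6), or β-hydride elimination of the allyl complex to a diene.
- Fallback, from 25, returning at 28: catalyst control over C1 with iridium. A rhenium-catalysed 1,3-transposition (Ph3SiOReO3, Et2O) converts 25 into the linear (E)-allylic alcohol F10. ClCO2Me and pyridine give the linear carbonate F11, and Bu4NF/AcOH gives the bis-phenol F12. [Ir(cod)Cl]2 with a chiral BINOL-derived phosphoramidite and Cs2CO3 then effects the branched-selective dearomatising allylation, in which the ligand fixes the configuration at C1, to give 28.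

## Further compounds

F1 | step 9 | 5-{3,3-bis[2,5-dimethoxy-4-(triisopropylsilyloxy)phenyl]-2-methylpropylidene}-2,2-dimethyl-1,3-dioxane-4,6-dione, C4 configured as in 10 | CC1(C)OC(=O)C(=C[C@@H](C)C(c2cc(OC)c(O[Si](C(C)C)(C(C)C)C(C)C)cc2OC)c2cc(OC)c(O[Si](C(C)C)(C(C)C)C(C)C)cc2OC)C(=O)O1
F2 | step 9 | 4-{1,1-bis[2,5-dimethoxy-4-(triisopropylsilyloxy)phenyl]propan-2-yl}-6,7-dimethoxy-3,4-dihydrochromen-2-one, C3 and C4 of ring A configured as in 22 | O=C1C[C@H](c2cc(OC)c(OC)cc2O1)[C@@H](C)C(c1cc(OC)c(O[Si](C(C)C)(C(C)C)C(C)C)cc1OC)c1cc(OC)c(O[Si](C(C)C)(C(C)C)C(C)C)cc1OC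
F3 | step 9 | trans-4-{1,1-bis[2,5-dimethoxy-4-(triisopropylsilyloxy)phenyl]propan-2-yl}-6,7-dimethoxy-3-methyl-3,4-dihydrochromen-2-one, C2, C3 and C4 of ring A configured as in 22 | O=C1[C@H](C)[C@H](c2cc(OC)c(OC)cc2O1)[C@@H](C)C(c1cc(OC)c(O[Si](C(C)C)(C(C)C)C(C)C)cc1OC)c1cc(OC)c(O[Si](C(C)C)(C(C)C)C(C)C)cc1OC
F4 | step 4 | bis[2,5-dimethoxy-4-(triisopropylsilyloxy)phenyl]methyl acetate | CC(=O)OC(c1cc(OC)c(O[Si](C(C)C)(C(C)C)C(C)C)cc1OC)c1cc(OC)c(O[Si](C(C)C)(C(C)C)C(C)C)cc1OC
F5 | step 4 | (4R)-4-benzyl-3-{(2S)-3,3-bis[2,5-dimethoxy-4-(triisopropylsilyloxy)phenyl]-2-methylpropanoyl}-1,3-oxazolidin-2-one | O=C1OC[C@@H](Cc2ccccc2)N1C(=O)[C@@H](C)C(c1cc(OC)c(O[Si](C(C)C)(C(C)C)C(C)C)cc1OC)c1cc(OC)c(O[Si](C(C)C)(C(C)C)C(C)C)cc1OC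
F6 | step 4 | (2S)-3,3-bis[2,5-dimethoxy-4-(triisopropylsilyloxy)phenyl]-2-methylpropan-1-ol | OC[C@@H](C)C(c1cc(OC)c(O[Si](C(C)C)(C(C)C)C(C)C)cc1OC)c1cc(OC)c(O[Si](C(C)C)(C(C)C)C(C)C)cc1OC
F7 | step 5 | 2-bromo-4,5-dimethoxyphenol | COc1cc(O)c(Br)cc1OC
F8 | step 5 | 1-bromo-4,5-dimethoxy-2-(prop-2-enyloxy)benzene | C=CCOc1cc(OC)c(OC)cc1Br
F9 | step 5 | (2S)-3,3-bis[2,5-dimethoxy-4-(triisopropylsilyloxy)phenyl]-1-[4,5-dimethoxy-2-(prop-2-enyloxy)phenyl]-2-methylpropan-1-ol, both C3 epimers | C=CCOc1cc(OC)c(OC)cc1C(O)[C@@H](C)C(c1cc(OC)c(O[Si](C(C)C)(C(C)C)C(C)C)cc1OC)c1cc(OC)c(O[Si](C(C)C)(C(C)C)C(C)C)cc1OC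
F10 | step 15 | (2E)-7,7-bis[2,5-dimethoxy-4-(triisopropylsilyloxy)phenyl]-4,6-dimethyl-5-(2,4,5-trimethoxyphenyl)hept-2-en-1-ol, C2, C3 and C4 of ring A configured as in 25 | OC/C=C/[C@H](C)[C@H](c1cc(OC)c(OC)cc1OC)[C@@H](C)C(c1cc(OC)c(O[Si](C(C)C)(C(C)C)C(C)C)cc1OC)c1cc(OC)c(O[Si](C(C)C)(C(C)C)C(C)C)cc1OC
F11 | step 15 | methyl carbonate of F10 | COC(=O)OC/C=C/[C@H](C)[C@H](c1cc(OC)c(OC)cc1OC)[C@@H](C)C(c1cc(OC)c(O[Si](C(C)C)(C(C)C)C(C)C)cc1OC)c1cc(OC)c(O[Si](C(C)C)(C(C)C)C(C)C)cc1OC
F12 | step 15 | (2E)-7,7-bis(4-hydroxy-2,5-dimethoxyphenyl)-4,6-dimethyl-5-(2,4,5-trimethoxyphenyl)hept-2-en-1-yl methyl carbonate, configured as in 27 | COC(=O)OC/C=C/[C@H](C)[C@H](c1cc(OC)c(OC)cc1OC)[C@@H](C)C(c1cc(OC)c(O)cc1OC)c1cc(OC)c(O)cc1OC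
A1 | alternative 1 | meso all-cis 3,5-bis(2,4,5-trimethoxyphenyl) 8-aminoquinoline carboxamide of ring A with C1 as ethylene ketal | O=C(Nc1cccc2cccnc12)[C@@H]1[C@H](c2cc(OC)c(OC)cc2OC)CC2(OCCO2)C[C@@H]1c1cc(OC)c(OC)cc1OC
A2 | alternative 1 | 1-iodo-2,4,5-trimethoxybenzene | COc1cc(OC)c(OC)cc1I
A3 | alternative 1 | N-(quinolin-8-yl)-1,4-dioxaspiro[4.5]decane-8-carboxamide | O=C(Nc1cccc2cccnc12)C1CCC2(CC1)OCCO2
A4 | alternative 2 | all-trans 6-ethyl-3-methyl-5-nitro-4-(2,4,5-trimethoxyphenyl)cyclohex-1-ene-1-carbaldehyde | CC[C@@H]1[C@@H]([N+](=O)[O-])[C@H](c2cc(OC)c(OC)cc2OC)[C@@H](C)C=C1C=O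
A5 | alternative 2 | 1,2,4-trimethoxy-5-[(E)-2-nitroethenyl]benzene | COc1cc(OC)c(/C=C/[N+](=O)[O-])cc1OC
A6 | alternative 2 | (E)-pent-2-enal | CC/C=C/C=O
A7 | alternative 3 | 1-vinyl spirodienone with one free phenol on the C5 aryl, identical with 28 | C=C[C@@H]1[C@H](C)[C@H](c2cc(OC)c(OC)cc2OC)[C@@H](C)[C@H](c2cc(OC)c(O)cc2OC)[C@]12C=C(OC)C(=O)C=C2OC
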